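**Assumption:** tricyclic compounds are numbered as tricyclo[5.4.0.0(2,8)]undecane: C1 = ring-fusion CH next to the ketone C11, C2 = C(CH3), C3 and C5 = ester-bearing carbons, C6 = C(CH3)2, C7 and C8 = remaining cyclobutane CH, C9=C10 = enone alkene. The target is then (1R,2R,3R,5R,7S,8R). Bicyclic intermediates are numbered as bicyclo[3.1.1]heptane with C1 = CH next to the methylidene carbon C2, C4 = CH–OSi, C6 = former cyclobutanone carbon, C7 = C(CH3)(CH2O).

## Retrosynthetic overview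

1. Target ⇐ double acylation and late unveiling of the enone from a tricyclic anti-1,3-diol; the diol ⇐ β-hydroxy ketone (directed anti reduction) ⇐ cycloheptenone (catalyst-controlled β-borylation/oxidation).
2. Seven-membered ring (formed last) ⇐ intramolecular aldol condensation of a keto-aldehyde held on the bicyclo[3.1.1]heptane (key ring closure).
3. Keto-aldehyde ⇐ seven-membered lactone opened by MeLi; lactone ⇐ tethered ester-enolate aldol onto the cyclobutanone, then radical deoxygenation (sets C7–H).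
4. Cyclobutane and six-membered ring (formed first, together) ⇐ intramolecular vinylketene–alkene [2+2]; the C5 silyloxy stereocentre of the acyclic acid controls the face.
5. Acyclic acid ⇐ asymmetric vinylogous Mukaiyama aldol joining an enal (from prenyl chloride) and a silyl dienolate (from 3-methylbut-2-enoyl chloride).

## Route

Step 1
Reactants: 1 1-chloro-3-methylbut-2-ene (prenyl chloride)
Product: 2 (2E)-4-chloro-2-methylbut-2-en-1-ol
Conditions: SeO2 (0.1 equiv), tBuOOH (2 equiv), salicylic acid (cat.), CH2Cl2, 0 °C to rt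
Reagents that add atoms: tert-butyl hydroperoxide, CC(C)(C)OO; selenium dioxide (oxygen carrier), O=[Se]=O
Why: Sharpless catalytic SeO2 allylic oxidation (ene reaction then [2,3]-shift) hydroxylates only the (E)-methyl group of the trisubstituted alkene, which fixes the alkene geometry needed later in the cyclobutane.

Step 2
Reactants: 2 (2E)-4-chloro-2-methylbut-2-en-1-ol
Product: 3 (2E)-4-chloro-2-methylbut-2-en-1-yl 2-methylpropanoate
Conditions: iPrCOCl (1.1 equiv), iPr2NEt (1.3 equiv), DMAP (cat.), CH2Cl2, 0 °C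
Reagents that add atoms: 2-methylpropanoyl chloride, CC(C)C(Cl)=O
Why: Nucleophilic acyl substitution gives the isobutyrate, which serves as protecting group now and as the tethered aldol donor in step 9.

Step 3
Reactants: 3 (2E)-4-chloro-2-methylbut-2-en-1-yl 2-methylpropanoate
Product: 4 (2E)-2-methyl-4-oxobut-2-en-1-yl 2-methylpropanoate
Conditions: N-methylmorpholine N-oxide (4 equiv), NaI (cat.), 4 Å MS, MeCN, rt
Reagents that add atoms: 4-methylmorpholine 4-oxide, C[N+]1([O-])CCOCC1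
Why: Ganem oxidation (SN2 displacement of the allylic chloride by the N-oxide oxygen, then elimination) gives the enal without touching the ester or the E alkene.

Step 4
Reactants: 5 3-methylbut-2-enoyl chloride
Product: 6 tert-butyl 3-methylbut-2-enoate
Conditions: LiOtBu (1.05 equiv), THF, −78 °C to 0 °C
Reagents that add atoms: lithium tert-butoxide, [Li+].CC(C)(C)[O-]
Why: Acyl substitution by the alkoxide gives the tert-butyl ester; any deconjugated isomer is harmless because both give the same dienolate.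

Step 5
Reactants: 6 tert-butyl 3-methylbut-2-enoate
Product: 7 tert-butyl[(1-tert-butoxy-3-methylbuta-1,3-dien-1-yl)oxy]dimethylsilane
Conditions: LiN(iPr)2 (commercial solution, 1.1 equiv), THF, −78 °C; TBSCl, DMPU, −78 °C to rt
Reagents that add atoms: tert-butyl(chloro)dimethylsilane, CC(C)(C)[Si](C)(C)Cl
Why: Kinetic γ-deprotonation of the senecioate and O-silylation give the silyl dienolate (silyl ketene acetal formation).

Step 6
Reactants: 4 (2E)-2-methyl-4-oxobut-2-en-1-yl 2-methylpropanoate; 7 tert-butyl[(1-tert-butoxy-3-methylbuta-1,3-dien-1-yl)oxy]dimethylsilane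
Product: 9 tert-butyl (2E,5S,6E)-5-hydroxy-3,7-dimethyl-8-(2-methylpropanoyloxy)octa-2,6-dienoate, via trichlorosilyl ether 8 (not isolated)
Conditions: SiCl4 (1.1 equiv), Denmark (S,S)-bisphosphoramide (5 mol %), iPr2NEt (10 mol %), CH2Cl2, −78 °C; aq. NaHCO3/KF work-up
Reagents that add atoms: none
Why: Lewis-base-activated SiCl4 vinylogous Mukaiyama aldol, γ-selective, in which the chiral phosphoramide-bound silicon cation directs addition to the Si face of the enal to set 5S (the sense is checked by Mosher analysis and the antipodal catalyst is used if it proves opposite).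

Step 7
Reactants: 9 tert-butyl (2E,5S,6E)-5-hydroxy-3,7-dimethyl-8-(2-methylpropanoyloxy)octa-2,6-dienoate
Product: 11 (2E,5S,6E)-5-(tert-butyldimethylsilyloxy)-3,7-dimethyl-8-(2-methylpropanoyloxy)octa-2,6-dienoic acid, via bis-silyl compound 10 (not isolated)
Conditions: TBSOTf (2.5 equiv), 2,6-lutidine (4 equiv), CH2Cl2, −78 °C to rt; then MeOH/H2O, K2CO3 (cat.), 0 °C, pH 4 work-up
Reagents that add atoms: tert-butyldimethylsilyl trifluoromethanesulfonate, CC(C)(C)[Si](C)(C)OS(=O)(=O)C(F)(F)F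
Why: One pot O-silylation of the alcohol and silyl-triflate-mediated tert-butyl ester cleavage (loss of isobutene) to the silyl ester, which alone hydrolyses in the mild aqueous stage.

Step 8
Reactants: 11 (2E,5S,6E)-5-(tert-butyldimethylsilyloxy)-3,7-dimethyl-8-(2-methylpropanoyloxy)octa-2,6-dienoic acid
Product: 14 [(1R,4S,5R,7R)-4-(tert-butyldimethylsilyloxy)-7-methyl-2-methylidene-6-oxobicyclo[3.1.1]heptan-7-yl]methyl 2-methylpropanoate, via acid chloride 12 (not isolated), via vinylketene 13 (not isolated)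
Conditions: 1-chloro-N,N,2-trimethylprop-1-en-1-amine (1.2 equiv), CH2Cl2, 0 °C to rt; then slow addition to Et3N (3 equiv), toluene, 110 °C, 0.01 M
Reagents that add atoms: none
Why: Snider-type intramolecular vinylketene–alkene [2+2] cycloaddition in which the ketene carbonyl carbon bonds to the less substituted alkene carbon (bridged bicyclo[3.1.1]heptan-6-one), the E alkene places the methyl syn to the three-carbon bridge, and allylic 1,3-strain (C5–H eclipsing the alkene) sends the ketene to the face anti to the silyloxy group, so 5S fixes all three new stereocentres.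

Step 9
Reactants: 14 [(1R,4S,5R,7R)-4-(tert-butyldimethylsilyloxy)-7-methyl-2-methylidene-6-oxobicyclo[3.1.1]heptan-7-yl]methyl 2-methylpropanoate
Product: 17 O-[(11S)-11-(tert-butyldimethylsilyloxy)-2,6,6-trimethyl-9-methylidene-5-oxo-4-oxatricyclo[5.4.0.0(2,8)]undecan-7-yl] S-methyl carbonodithioate, via lithium aldolate 15 (not isolated), via lithium xanthate 16 (not isolated)
Conditions: LiN(SiMe3)2 (1.3 equiv), THF, −78 °C to −40 °C, 0.02 M; CS2 (5 equiv), −78 °C to −20 °C; MeI (6 equiv), to 0 °C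
Reagents that add atoms: carbon disulfide, S=C=S; iodomethane, CI
Why: Intramolecular ester-enolate aldol addition onto the strained, non-enolisable cyclobutanone, in which the C7–CH2O tether can deliver the C(CH3)2 carbon only to the face of C6 syn to C7 (seven-membered lactone), and the alkoxide is trapped as the xanthate before retro-aldol can occur.

Step 10
Reactants: 17 O-[(11S)-11-(tert-butyldimethylsilyloxy)-2,6,6-trimethyl-9-methylidene-5-oxo-4-oxatricyclo[5.4.0.0(2,8)]undecan-7-yl] S-methyl carbonodithioate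
Product: 18 (11S)-11-(tert-butyldimethylsilyloxy)-2,6,6-trimethyl-9-methylidene-4-oxatricyclo[5.4.0.0(2,8)]undecan-5-one
Conditions: Bu3SnH (1.5 equiv), AIBN (0.2 equiv), toluene, 100 °C
Reagents that add atoms: none
Why: Barton–McCombie deoxygenation in which the tertiary radical is held by the lactone bridge, so hydrogen can enter only from the open face and the C7–H centre of the target results (Chugaev elimination is impossible because it would need a bridgehead alkene).

Step 11
Reactants: 18 (11S)-11-(tert-butyldimethylsilyloxy)-2,6,6-trimethyl-9-methylidene-4-oxatricyclo[5.4.0.0(2,8)]undecan-5-one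
Product: 19 3-[4-(tert-butyldimethylsilyloxy)-7-(hydroxymethyl)-7-methyl-2-methylidenebicyclo[3.1.1]heptan-6-yl]-3-methylbutan-2-one (C6 side chain and C7 CH2OH cis, both anti to the C2–C4 bridge)
Conditions: MeLi (1.1 equiv), THF, −78 °C; AcOH quench at −78 °C
Reagents that add atoms: methyllithium, [Li]C
Why: Mono-addition of MeLi to the lactone, whose tetrahedral lithium lactolate persists at −78 °C and collapses on work-up to the α-quaternary methyl ketone and the primary alcohol.

Step 12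
Reactants: 19 3-[4-(tert-butyldimethylsilyloxy)-7-(hydroxymethyl)-7-methyl-2-methylidenebicyclo[3.1.1]heptan-6-yl]-3-methylbutan-2-one
Product: 20 4-(tert-butyldimethylsilyloxy)-7-methyl-6-(2-methyl-3-oxobutan-2-yl)-2-methylidenebicyclo[3.1.1]heptane-7-carbaldehyde
Conditions: Dess–Martin periodinane (1.3 equiv), CH2Cl2, 0 °C to rt
Reagents that add atoms: none
Why: Dess–Martin oxidation turns the neopentyl primary alcohol into a non-enolisable aldehyde and leaves ketone, silyl ether and alkene untouched.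

Step 13 (key ring closure)
Reactants: 20 4-(tert-butyldimethylsilyloxy)-7-methyl-6-(2-methyl-3-oxobutan-2-yl)-2-methylidenebicyclo[3.1.1]heptane-7-carbaldehyde
Product: 22 (11S)-11-(tert-butyldimethylsilyloxy)-2,6,6-trimethyl-9-methylidenetricyclo[5.4.0.0(2,8)]undec-3-en-5-one, via aldol 21 (not isolated)
Conditions: KOH (0.5 equiv), MeOH/THF, 0 °C to 45 °C, 0.01 M
Reagents that add atoms: none
Why: Intramolecular aldol condensation in which the ketone can enolise only at its CH3 and the aldehyde has no α-hydrogen, the two groups are held 1,3-diaxial on the cyclobutane so only the seven-membered ring can close, and E1cB loss of water gives the enone and erases the uncontrolled carbinol centre.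

Step 14
Reactants: 22 (11S)-11-(tert-butyldimethylsilyloxy)-2,6,6-trimethyl-9-methylidenetricyclo[5.4.0.0(2,8)]undec-3-en-5-one
Product: 24 (3R,11S)-11-(tert-butyldimethylsilyloxy)-3-hydroxy-2,6,6-trimethyl-9-methylidenetricyclo[5.4.0.0(2,8)]undecan-5-one, via boryl ketone 23 (not isolated)
Conditions: B2pin2 (1.2 equiv), CuCl (5 mol %), NaOtBu (10 mol %), (R,S)-Josiphos (6 mol %), MeOH (2 equiv), THF, rt; then NaBO3·4H2O, THF/H2O, rt
Reagents that add atoms: sodium perborate, [Na+].[Na+].O[B-]1(O)OO[B-](O)(O)OO1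
Why: Copper-catalysed enantioselective conjugate borylation followed by stereoretentive C–B oxidation; because the enone lies in the local mirror plane of the carbon framework the substrate has little facial bias and the ligand decides C3 (the ligand antipode that gives 3R is retained after Mosher analysis).

Step 15
Reactants: 24 (3R,11S)-11-(tert-butyldimethylsilyloxy)-3-hydroxy-2,6,6-trimethyl-9-methylidenetricyclo[5.4.0.0(2,8)]undecan-5-one
Product: 25 (3R,5R,11S)-11-(tert-butyldimethylsilyloxy)-2,6,6-trimethyl-9-methylidenetricyclo[5.4.0.0(2,8)]undecane-3,5-diol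
Conditions: Me4NBH(OAc)3 (5 equiv), MeCN/AcOH 1:1, −30 °C
Reagents that add atoms: none
Why: Evans–Saksena reduction, in which the alkoxy(diacetoxy)borohydride formed on the C3 hydroxyl delivers hydride intramolecularly to the same face of the C5 ketone and so gives the trans (anti) 1,3-diol with 5R.

Step 16
Reactants: 25 (3R,5R,11S)-11-(tert-butyldimethylsilyloxy)-2,6,6-trimethyl-9-methylidenetricyclo[5.4.0.0(2,8)]undecane-3,5-diol; 5 3-methylbut-2-enoyl chloride
Product: 26 (3R,5R,11S)-11-(tert-butyldimethylsilyloxy)-2,6,6-trimethyl-9-methylidenetricyclo[5.4.0.0(2,8)]undecane-3,5-diyl bis(3-methylbut-2-enoate)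
Conditions: 5 (4 equiv), pyridine, DMAP (2 equiv), CH2Cl2, 0 °C to 40 °C
Reagents that add atoms: 3-methylbut-2-enoyl chloride (5), CC(C)=CC(Cl)=O
Why: DMAP-catalysed acylation (acylpyridinium) of both hindered secondary alcohols; any deconjugated 3-methylbut-3-enoate formed through the vinylketene is re-conjugated by the DBU of step 18.

Step 17
Reactants: 26 (3R,5R,11S)-11-(tert-butyldimethylsilyloxy)-2,6,6-trimethyl-9-methylidenetricyclo[5.4.0.0(2,8)]undecane-3,5-diyl bis(3-methylbut-2-enoate)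
Product: 27 (3R,5R,11S)-11-hydroxy-2,6,6-trimethyl-9-methylidenetricyclo[5.4.0.0(2,8)]undecane-3,5-diyl bis(3-methylbut-2-enoate)
Conditions: HF·pyridine, pyridine/THF, 0 °C to rt
Reagents that add atoms: none
Why: Fluoride-driven desilylation under buffered conditions spares the two esters and the acid-sensitive methylidene-bicyclo[3.1.1]heptane.

Step 18
Reactants: 27 (3R,5R,11S)-11-hydroxy-2,6,6-trimethyl-9-methylidenetricyclo[5.4.0.0(2,8)]undecane-3,5-diyl bis(3-methylbut-2-enoate)
Product: 29 (1R,2R,3R,5R,7S,8R)-2,6,6,9-tetramethyl-11-oxotricyclo[5.4.0.0(2,8)]undec-9-ene-3,5-diyl bis(3-methylbut-2-enoate) (CNP0105062.1), via exocyclic enone 28 (not isolated)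
Conditions: Dess–Martin periodinane (1.5 equiv), CH2Cl2, 0 °C to rt; then DBU (0.2 equiv), CH2Cl2, 0 °C
Reagents that add atoms: none
Why: Dess–Martin oxidation to the ketone, then base-mediated isomerisation of the β,γ-methylidene into conjugation; the bridgehead side cannot enolise, so only C10 is deprotonated and the 9-methyl-9-en-11-one forms.

## Compound list

1 | 1-chloro-3-methylbut-2-ene | CC(C)=CCCl | starting material
2 | (2E)-4-chloro-2-methylbut-2-en-1-ol | OC/C(C)=C/CCl | intermediate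
3 | (2E)-4-chloro-2-methylbut-2-en-1-yl 2-methylpropanoate | CC(C)C(=O)OC/C(C)=C/CCl | intermediate
4 | (2E)-2-methyl-4-oxobut-2-en-1-yl 2-methylpropanoate | CC(C)C(=O)OC/C(C)=C/C=O | intermediate
5 | 3-methylbut-2-enoyl chloride | CC(C)=CC(Cl)=O | starting material
6 | tert-butyl 3-methylbut-2-enoate | CC(C)=CC(=O)OC(C)(C)C | intermediate
7 | tert-butyl[(1-tert-butoxy-3-methylbuta-1,3-dien-1-yl)oxy]dimethylsilane | C=C(C)C=C(OC(C)(C)C)O[Si](C)(C)C(C)(C)C | intermediate
8 | tert-butyl (2E,5S,6E)-3,7-dimethyl-8-(2-methylpropanoyloxy)-5-(trichlorosilyloxy)octa-2,6-dienoate | CC(C)C(=O)OC/C(C)=C/[C@@H](O[Si](Cl)(Cl)Cl)C/C(C)=C/C(=O)OC(C)(C)C | intermediate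
9 | tert-butyl (2E,5S,6E)-5-hydroxy-3,7-dimethyl-8-(2-methylpropanoyloxy)octa-2,6-dienoate | CC(C)C(=O)OC/C(C)=C/[C@@H](O)C/C(C)=C/C(=O)OC(C)(C)C | intermediate
10 | tert-butyldimethylsilyl (2E,5S,6E)-5-(tert-butyldimethylsilyloxy)-3,7-dimethyl-8-(2-methylpropanoyloxy)octa-2,6-dienoate | CC(C)C(=O)OC/C(C)=C/[C@@H](O[Si](C)(C)C(C)(C)C)C/C(C)=C/C(=O)O[Si](C)(C)C(C)(C)C | intermediate
11 | (2E,5S,6E)-5-(tert-butyldimethylsilyloxy)-3,7-dimethyl-8-(2-methylpropanoyloxy)octa-2,6-dienoic acid | CC(C)C(=O)OC/C(C)=C/[C@@H](O[Si](C)(C)C(C)(C)C)C/C(C)=C/C(=O)O | intermediate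
12 | (2E,5S,6E)-5-(tert-butyldimethylsilyloxy)-3,7-dimethyl-8-(2-methylpropanoyloxy)octa-2,6-dienoyl chloride | CC(C)C(=O)OC/C(C)=C/[C@@H](O[Si](C)(C)C(C)(C)C)C/C(C)=C/C(Cl)=O | intermediate
13 | (5S,6E)-5-(tert-butyldimethylsilyloxy)-7-methyl-3-methylidene-8-(2-methylpropanoyloxy)octa-1,6-dien-1-one (vinylketene) | CC(C)C(=O)OC/C(C)=C/[C@@H](O[Si](C)(C)C(C)(C)C)CC(=C)C=C=O | intermediate
14 | [(1R,4S,5R,7R)-4-(tert-butyldimethylsilyloxy)-7-methyl-2-methylidene-6-oxobicyclo[3.1.1]heptan-7-yl]methyl 2-methylpropanoate (silyloxy on the C6 side, 7-methyl syn to the C2–C4 bridge) | CC(C)C(=O)OC[C@@]2(C)[C@@H]3[C@@H](O[Si](C)(C)C(C)(C)C)CC(=C)[C@H]2C3=O | intermediate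
15 | lithium (11S)-11-(tert-butyldimethylsilyloxy)-2,6,6-trimethyl-9-methylidene-5-oxo-4-oxatricyclo[5.4.0.0(2,8)]undecan-7-olate | O=C1OC[C@@]2(C)[C@@H]3[C@@H](O[Si](C)(C)C(C)(C)C)CC(=C)[C@H]2[C@]3([O-])C1(C)C.[Li+] | intermediate
16 | lithium O-[(11S)-11-(tert-butyldimethylsilyloxy)-2,6,6-trimethyl-9-methylidene-5-oxo-4-oxatricyclo[5.4.0.0(2,8)]undecan-7-yl] carbonodithioate | O=C1OC[C@@]2(C)[C@@H]3[C@@H](O[Si](C)(C)C(C)(C)C)CC(=C)[C@H]2[C@]3(OC(=S)[S-])C1(C)C.[Li+] | intermediate
17 | O-[(11S)-11-(tert-butyldimethylsilyloxy)-2,6,6-trimethyl-9-methylidene-5-oxo-4-oxatricyclo[5.4.0.0(2,8)]undecan-7-yl] S-methyl carbonodithioate | O=C1OC[C@@]2(C)[C@@H]3[C@@H](O[Si](C)(C)C(C)(C)C)CC(=C)[C@H]2[C@]3(OC(=S)SC)C1(C)C | intermediate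
18 | (11S)-11-(tert-butyldimethylsilyloxy)-2,6,6-trimethyl-9-methylidene-4-oxatricyclo[5.4.0.0(2,8)]undecan-5-one (C7–H as in the target) | O=C1OC[C@@]2(C)[C@@H]3[C@@H](O[Si](C)(C)C(C)(C)C)CC(=C)[C@H]2[C@@H]3C1(C)C | intermediate
19 | 3-[4-(tert-butyldimethylsilyloxy)-7-(hydroxymethyl)-7-methyl-2-methylidenebicyclo[3.1.1]heptan-6-yl]-3-methylbutan-2-one | OC[C@@]2(C)[C@@H]3[C@@H](O[Si](C)(C)C(C)(C)C)CC(=C)[C@H]2[C@@H]3C(C)(C)C(C)=O | intermediate
20 | 4-(tert-butyldimethylsilyloxy)-7-methyl-6-(2-methyl-3-oxobutan-2-yl)-2-methylidenebicyclo[3.1.1]heptane-7-carbaldehyde | O=C[C@@]2(C)[C@@H]3[C@@H](O[Si](C)(C)C(C)(C)C)CC(=C)[C@H]2[C@@H]3C(C)(C)C(C)=O | intermediate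
21 | (11S)-11-(tert-butyldimethylsilyloxy)-3-hydroxy-2,6,6-trimethyl-9-methylidenetricyclo[5.4.0.0(2,8)]undecan-5-one, C3 epimers | O=C1CC(O)[C@@]2(C)[C@@H]3[C@@H](O[Si](C)(C)C(C)(C)C)CC(=C)[C@H]2[C@@H]3C1(C)C | intermediate
22 | (11S)-11-(tert-butyldimethylsilyloxy)-2,6,6-trimethyl-9-methylidenetricyclo[5.4.0.0(2,8)]undec-3-en-5-one | O=C1C=C[C@@]2(C)[C@@H]3[C@@H](O[Si](C)(C)C(C)(C)C)CC(=C)[C@H]2[C@@H]3C1(C)C | intermediate
23 | (11S)-11-(tert-butyldimethylsilyloxy)-2,6,6-trimethyl-9-methylidene-3-(4,4,5,5-tetramethyl-1,3,2-dioxaborolan-2-yl)tricyclo[5.4.0.0(2,8)]undecan-5-one (boron where the C3 oxygen of the target sits) | O=C1C[C@@H](B4OC(C)(C)C(C)(C)O4)[C@@]2(C)[C@@H]3[C@@H](O[Si](C)(C)C(C)(C)C)CC(=C)[C@H]2[C@@H]3C1(C)C | intermediate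
24 | (3R,11S)-11-(tert-butyldimethylsilyloxy)-3-hydroxy-2,6,6-trimethyl-9-methylidenetricyclo[5.4.0.0(2,8)]undecan-5-one | O=C1C[C@@H](O)[C@@]2(C)[C@@H]3[C@@H](O[Si](C)(C)C(C)(C)C)CC(=C)[C@H]2[C@@H]3C1(C)C | intermediate
25 | (3R,5R,11S)-11-(tert-butyldimethylsilyloxy)-2,6,6-trimethyl-9-methylidenetricyclo[5.4.0.0(2,8)]undecane-3,5-diol | O[C@@H]1C[C@@H](O)[C@@]2(C)[C@@H]3[C@@H](O[Si](C)(C)C(C)(C)C)CC(=C)[C@H]2[C@@H]3C1(C)C | intermediate
26 | (3R,5R,11S)-11-(tert-butyldimethylsilyloxy)-2,6,6-trimethyl-9-methylidenetricyclo[5.4.0.0(2,8)]undecane-3,5-diyl bis(3-methylbut-2-enoate) | CC(C)=CC(=O)O[C@@H]1C[C@@H](OC(=O)C=C(C)C)[C@@]2(C)[C@@H]3[C@@H](O[Si](C)(C)C(C)(C)C)CC(=C)[C@H]2[C@@H]3C1(C)C | intermediate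
27 | (3R,5R,11S)-11-hydroxy-2,6,6-trimethyl-9-methylidenetricyclo[5.4.0.0(2,8)]undecane-3,5-diyl bis(3-methylbut-2-enoate) | CC(C)=CC(=O)O[C@@H]1C[C@@H](OC(=O)C=C(C)C)[C@@]2(C)[C@@H]3[C@@H](O)CC(=C)[C@H]2[C@@H]3C1(C)C | intermediate
28 | (3R,5R)-2,6,6-trimethyl-9-methylidene-11-oxotricyclo[5.4.0.0(2,8)]undecane-3,5-diyl bis(3-methylbut-2-enoate) | CC(C)=CC(=O)O[C@@H]1C[C@@H](OC(=O)C=C(C)C)[C@@]2(C)[C@@H]3C(=O)CC(=C)[C@H]2[C@@H]3C1(C)C | intermediate
29 | (1R,2R,3R,5R,7S,8R)-2,6,6,9-tetramethyl-11-oxotricyclo[5.4.0.0(2,8)]undec-9-ene-3,5-diyl bis(3-methylbut-2-enoate), CNP0105062.1 | CC(C)=CC(=O)O[C@@H]1C[C@@H](OC(=O)C=C(C)C)[C@@]2(C)[C@@H]3C(=O)C=C(C)[C@H]2[C@@H]3C1(C)C | target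

## Step count and risks

Total step count: 18. Longest linear sequence: 16 steps (steps 1–3, then 6–18). The second fragment (steps 4–5) joins at step 6.

The three steps most likely to fail:

**Step 8 (vinylketene [2+2]).** The alkene carries two allylic oxygens and is less nucleophilic than in the geranic acid precedent, so ketene dimerisation or deprotonation at the wrong γ-position may win. The fallback sets out from 11. Pyrrolidine with EDC·HCl and HOBt gives the pyrrolidine amide F1. Tf2O and 2,6-di-tert-butyl-4-methylpyridine in 1,2-dichloroethane (0 °C to 80 °C) turn it into the much more electrophilic vinylketeniminium ion, whose intramolecular [2+2] gives the cyclobutaniminium triflate F2. Aqueous NaHCO3 hydrolysis of the iminium returns to the route at 14.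

**Step 9 (tethered ester-enolate aldol and xanthate trapping).** Enolisation of the hindered isobutyrate may be slow, and the congested aldolate may revert before it is trapped. The fallback sets out from 14. K2CO3 in MeOH removes the isobutyrate to give the hydroxymethyl cyclobutanone F3, and 2-bromo-2-methylpropanoyl bromide with pyridine gives the bromo ester F4. SmI2 (2.2 equiv, THF, −78 °C) then effects an intramolecular Reformatsky reaction under neutral conditions to the free hydroxy lactone F5, which is isolated. Methyl chlorooxoacetate with DMAP gives the methyl oxalate F6, and Bu3SnH/AIBN in toluene at 100 °C deoxygenates it, returning to the route at 18.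

**Step 14 (enantioselective β-borylation).** The β-carbon is neopentyl and the level and sense of ligand control on this enone are untested. The fallback sets out from 22. Catalyst-controlled nucleophilic epoxidation (tBuOOH, La(OiPr)3, BINOL of the required handedness, Ph3As=O, THF, 4 Å MS) gives the epoxy ketone F7; its epimer is removed by chromatography. SmI2 in THF/MeOH at −78 °C cleaves the Cα–O bond and returns to the route at 24.

Further compounds
F1 | step 8 | (2E,5S,6E)-5-(tert-butyldimethylsilyloxy)-3,7-dimethyl-8-(2-methylpropanoyloxy)-1-(pyrrolidin-1-yl)octa-2,6-dien-1-one | CC(C)C(=O)OC/C(C)=C/[C@@H](O[Si](C)(C)C(C)(C)C)C/C(C)=C/C(=O)N1CCCC1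
F2 | step 8 | 1-[4-(tert-butyldimethylsilyloxy)-7-methyl-2-methylidene-7-(2-methylpropanoyloxymethyl)bicyclo[3.1.1]heptan-6-ylidene]pyrrolidinium triflate | CC(C)C(=O)OC[C@@]2(C)[C@@H]3[C@@H](O[Si](C)(C)C(C)(C)C)CC(=C)[C@H]2C3=[N+]1CCCC1.[O-]S(=O)(=O)C(F)(F)F
F3 | step 9 | 4-(tert-butyldimethylsilyloxy)-7-(hydroxymethyl)-7-methyl-2-methylidenebicyclo[3.1.1]heptan-6-one | OC[C@@]2(C)[C@@H]3[C@@H](O[Si](C)(C)C(C)(C)C)CC(=C)[C@H]2C3=O
F4 | step 9 | [4-(tert-butyldimethylsilyloxy)-7-methyl-2-methylidene-6-oxobicyclo[3.1.1]heptan-7-yl]methyl 2-bromo-2-methylpropanoate | CC(C)(Br)C(=O)OC[C@@]2(C)[C@@H]3[C@@H](O[Si](C)(C)C(C)(C)C)CC(=C)[C@H]2C3=O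
F5 | step 9 | (11S)-11-(tert-butyldimethylsilyloxy)-7-hydroxy-2,6,6-trimethyl-9-methylidene-4-oxatricyclo[5.4.0.0(2,8)]undecan-5-one | O=C1OC[C@@]2(C)[C@@H]3[C@@H](O[Si](C)(C)C(C)(C)C)CC(=C)[C@H]2[C@]3(O)C1(C)C
F6 | step 9 | (11S)-11-(tert-butyldimethylsilyloxy)-2,6,6-trimethyl-9-methylidene-5-oxo-4-oxatricyclo[5.4.0.0(2,8)]undecan-7-yl methyl oxalate | O=C1OC[C@@]2(C)[C@@H]3[C@@H](O[Si](C)(C)C(C)(C)C)CC(=C)[C@H]2[C@]3(OC(=O)C(=O)OC)C1(C)C
F7 | step 14 | (11S)-11-(tert-butyldimethylsilyloxy)-3,4-epoxy-2,6,6-trimethyl-9-methylidenetricyclo[5.4.0.0(2,8)]undecan-5-one (epoxide oxygen on the face of the later C3 hydroxyl) | O=C1[C@H]4O[C@H]4[C@@]2(C)[C@@H]3[C@@H](O[Si](C)(C)C(C)(C)C)CC(=C)[C@H]2[C@@H]3C1(C)C
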